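The readings were computed from invented constants, noise included.

Count turnovers before you fit anything. The flasks, readings and questions are these.

| flask | Z | E | X | time |
|---|---|---|---|---|
| beta | 80.0 mM | 160 mM | 0.400 mM |  |
| theta | 80.0 mM | 160 mM | 0.800 mM |  |
| zeta | 80.0 mM | 480 mM | 0.400 mM |  |
| gamma | 160 mM | 160 mM | 0.400 mM |  |
| alpha | 80.0 mM | 160 mM | 0.400 mM | 150 min |

- beta run (time / min: [J] / mM): 4.3: 3.8; 13: 7.9; 25: 14.1; 39: 19.0; 56: 25.7; 75: 30.4
- theta run (time / min: [J] / mM): 4.3: 5.7; 13: 11.8; 25: 17.9; 39: 22.7; 56: 28.4; 75: 32.2
- zeta run (time / min: [J] / mM): 4.3: 9.9; 13: 21.4; 25: 31.4; 39: 40.4; 56: 52.0; 75: 58.6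
- gamma run (time / min: [J] / mM): 4.3: 7.6; 13: 16.6; 25: 26.5; 39: 35.7; 56: 45.6; 75: 55.1

(readings scatter by 0.8 mM)

- Overall: Z + E -> J, with X as catalyst.
- Constant volume, constant temperature.
- Bound and free are read together.
- "The second partner" is E.
- An order is taken over about fifteen percent of the charge, up and down.

1. order of the initial rate in [E], near the charge of the beta run, the rate being that where two percent of its Z are J
2. order of the initial rate in [Z], near the charge of the beta run, the rate being that where two percent of its Z are J (one fixed amount of J, the same in the runs compared)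
3. J in the alpha run at 150 min, as a share of the Z charged

1. The theta and beta runs differ in X by 0.400 mM. Theta leads beta in J by 3.90 mM at 13 min and by 3.70 mM at 39 min, so the lead stops growing early. Over the 13 min, 25 min and 39 min readings it averages 3.80 mM.

2. I divide that lead by the extra X and get 9.50. This is the turnover number, the J that one X adds before the lead stops growing, at the Z and E of these two runs. Its scatter is about 1.63. In the alpha run, X should therefore add about 3.80 mM of J.

3. After 25 min I treat the flask as Z and E reacting without X. I use a clock that runs steadily for such a reaction: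

clock = ln[(E/Z)(Z at start/E at start)]/(E at start − Z at start).

In the beta run it reads 1.27 L mol⁻¹ at 25 min and 3.34 L mol⁻¹ at 75 min. Its speed is 0.0414 L mol⁻¹ min⁻¹.

4. Running the beta clock on to 150 min gives 57.4 % of the Z in the alpha run.

5. The weak link is that speed, which rests on two readings of one run. The zeta run, at 480 mM of E, gives 0.0379 L mol⁻¹ min⁻¹ over the same times, slower than beta. I take the mean, 0.0397 L mol⁻¹ min⁻¹. The alpha clock at 150 min then reads 6.32 L mol⁻¹, which gives 45.4 mM of J, or 56.8 %. I commit to that.

The forecast gives 55 % for the alpha run, lower than mine. It gives orders of 0.93 in E and 1 in Z, on which I reckon nothing. It reads the runs as “a fast-dying catalytic part on top of a steady background”.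

The alpha run gives 55.6 %, below my figure, and that is 44.5 mM of J. The orders are 0.96 in E and 0.83 in Z, the second below the forecast's 1. The turnover number credits X with 8.55 % of the J in the alpha run.

    X + Z ⇌ XZ, settled at all times (21.50 L mol⁻¹)
    XZ + E ⇌ XZE, settled at all times (1.350 L mol⁻¹)
    XZE → J + X (12.42 min⁻¹)
    X + E → Qi + E (2.550 L mol⁻¹ min⁻¹)
    Z + E → J (0.03804 L mol⁻¹ min⁻¹)

The theta run has the Z and E of the beta run, so the same turnover number credits its extra X with 3.80 mM of J. Divided by Z times E at the 25 min reading of the beta run, that lead is a clock step of 0.395 L mol⁻¹, which the clock covers in 9.95 min. The theta run reaches half its Z 9.80 min before the beta run.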